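**Assumptions (one line each)**
- Sigmoidin B is (2S)-5'-prenyleriodictyol, and the given SMILES is the 2S enantiomer.
- 2',4',6'-Trihydroxyacetophenone (7) is commercial, made from phloroglucinol.
- Recombinant chalcone isomerase (CHI, Arabidopsis or Medicago, expressed in *E. coli*) is treated as an available reagent.

**Retrosynthesis**
- The pyranone ring is formed last. CHI converts the achiral, mirror-symmetric 2',4',6'-trihydroxychalcone (8) into the (2S)-flavanone by an oxa-Michael addition. The enzyme selects one enone face and one of the two equivalent ortho-OH groups, so this step breaks the symmetry and sets C2.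
- Chalcone 8 comes from a Claisen–Schmidt condensation of phloroacetophenone (7) with 3,4-dihydroxy-5-prenylbenzaldehyde (6).
- Aldehyde 6 comes from protocatechualdehyde (1) by 4-O-allylation, Claisen rearrangement to C5, and allyl-to-prenyl cross-metathesis.
- Both aromatic rings are present from the start. No protecting groups are used, so the free phenolic chalcone goes straight to the enzyme.

---

**Step 1**
Reactants: 1 (3,4-dihydroxybenzaldehyde); 2 (allyl bromide)
Product: 3 (4-allyloxy-3-hydroxybenzaldehyde)
Conditions: NaHCO3, DMF, 40 °C, 16 h
Reagents that add atoms: allyl bromide, C=CCBr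
Why: The 4-OH is para to the CHO and more acidic, so mild bicarbonate gives selective Williamson O-alkylation at O4 and leaves the 3-OH free. No stereocenter is formed.

**Step 2**
Reactants: 3
Product: 4 (5-allyl-3,4-dihydroxybenzaldehyde)
Conditions: PhNEt2, 200 °C (microwave, sealed, Ar), 30 min
Reagents that add atoms: none
Why: Thermal aromatic Claisen [3,3] rearrangement. One ortho position (C3) carries OH and the para position carries CHO, so the allyl group can only land on free C5, which gives the 3,4-dihydroxy-5-allyl pattern needed for the B ring.

**Step 3**
Reactants: 4; 5 (2-methyl-2-butene)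
Product: 6 (3,4-dihydroxy-5-(3-methylbut-2-en-1-yl)benzaldehyde)
Conditions: Hoveyda–Grubbs II (5 mol%), 1,4-benzoquinone (10 mol%), excess 2-methyl-2-butene (~20 equiv), CH2Cl2, 40 °C, sealed tube, 12 h
Reagents that add atoms: 2-methyl-2-butene, CC=C(C)C (supplies the =CMe2 terminus; propene is lost)
Why: Olefin cross-metathesis converts the terminal allyl alkene into the trisubstituted prenyl alkene. Benzoquinone suppresses Ru-hydride alkene isomerization, and the large excess of the trisubstituted partner drives the exchange.

**Step 4**
Reactants: 6; 7 (2',4',6'-trihydroxyacetophenone)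
Product: 8 ((E)-3-(3,4-dihydroxy-5-prenylphenyl)-1-(2,4,6-trihydroxyphenyl)prop-2-en-1-one)
Conditions: LiOH·H2O (8 equiv), MeOH/H2O 4:1, 7 (1.5 equiv), 40 °C, Ar, dark, 48 h; then cold 1 M HCl to pH 4, rapid EtOAc extraction and short silica plug
Reagents that add atoms: none
Why: Base-mediated Claisen–Schmidt (aldol condensation, then E1cB dehydration) gives the E-chalcone. In the polyphenoxide the chalcone stays open-chain, so it does not cyclize to racemic flavanone before workup. The product is achiral and has a mirror plane, so no stereocenter forms here.

**Step 5**
Reactants: 8
Product: 9 (sigmoidin B, (2S)-5,7,3',4'-tetrahydroxy-5'-prenylflavanone)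
Conditions: recombinant CHI (1–5 mol% by mass), 50 mM Tris-HCl pH 7.5, 5% DMSO, 2 mM sodium ascorbate, 25 °C, Ar, 30 min; then acidify to pH 5, extract with EtOAc, purify by prep-HPLC
Reagents that add atoms: none (isomerization)
Why: Chalcone isomerase catalyzes the intramolecular oxa-Michael ring closure (enzymatic desymmetrizing cyclization). The active site binds the s-cis chalcone and delivers the 6'-O to one enone face only, so C2 forms as S. The rate is about 10^7 times the uncatalyzed background, so the racemic route is outcompeted.
Proposed new method: The closest known reaction is CHI cyclization of naringenin or eriodictyol chalcone to (2S)-flavanones with >99% ee. The extension is the B-ring 5'-prenyl substrate, which I expect to fit because the B ring is only partly buried in the active site.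

---

**Consistency check**
- Ring sizes and substituents: the flavanone has a 6-membered pyranone with 5,7-diOH on the A ring, and the B ring has 3',4'-diOH and 5'-prenyl, matching the target SMILES.
- Stereochemistry: the target [C@@H] was worked out as (2S), and CHI gives (2S).
- Atom balance: 1 + 2 → 3 + HBr; 3 → 4 (isomer); 4 + 5 → 6 + propene; 6 + 7 → 8 + H2O; 8 → 9 (isomer).
- Functional groups: no protecting groups are used, and no step removes or reduces the prenyl alkene. The only step run in base (step 4) is acidified cold and quickly, and the final step is run at neutral pH, so the C2 stereocenter is not epimerized.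

---

**Compound list**

| No. | Name | SMILES | Role |
|---|---|---|---|
| 1 | 3,4-Dihydroxybenzaldehyde | O=Cc1ccc(O)c(O)c1 | starting material |
| 2 | Allyl bromide | C=CCBr | starting material (reagent) |
| 3 | 4-Allyloxy-3-hydroxybenzaldehyde | O=Cc1ccc(OCC=C)c(O)c1 | intermediate |
| 4 | 5-Allyl-3,4-dihydroxybenzaldehyde | O=Cc1cc(O)c(O)c(CC=C)c1 | intermediate |
| 5 | 2-Methyl-2-butene | CC=C(C)C | starting material (reagent) |
| 6 | 3,4-Dihydroxy-5-prenylbenzaldehyde | O=Cc1cc(O)c(O)c(CC=C(C)C)c1 | intermediate |
| 7 | 2',4',6'-Trihydroxyacetophenone | CC(=O)c1c(O)cc(O)cc1O | starting material |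
| 8 | (E)-2',3,4,4',6'-Pentahydroxy-5-prenylchalcone | O=C(/C=C/c1cc(O)c(O)c(CC=C(C)C)c1)c1c(O)cc(O)cc1O | intermediate |
| 9 | Sigmoidin B, (2S) | CC(C)=CCc1cc([C@@H]2CC(=O)c3c(O)cc(O)cc3O2)cc(O)c1O | target |

**Total steps:** 5. **Longest linear sequence:** 5 steps (1 → 3 → 4 → 6 → 8 → 9), with 7 entering at step 4.

**Three steps most likely to fail**
1. **Step 5 (CHI on the prenylated substrate).** The 5'-prenyl group may be poorly accepted, giving low turnover.
   - Fallback: cyclize 8 non-enzymatically (NaOAc, EtOH, reflux) to racemic sigmoidin B, then resolve by preparative chiral-phase HPLC to isolate the (2S)-enantiomer.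
2. **Step 4 (Claisen–Schmidt on fully unprotected polyphenols).** The polyanion deactivates both partners and catechol oxidation competes, so yield may be low.
   - Fallback: use a protecting-group strategy. Condense bis-MOM-protected 6 with 4',6'-bis-MOM-2'-hydroxyacetophenone, remove the MOM groups with mild acid, then cyclize with CHI or resolve as above.
3. **Step 3 (cross-metathesis on a free catechol aldehyde).** The free catechol may poison Ru, and alkene isomerization can give mixtures.
   - Fallback: drop metathesis. Start from 5-bromo-3,4-dihydroxybenzaldehyde, protect it as the bis-MOM ether, install the prenyl group by a Pd- or Cu-catalyzed prenyl-metal cross-coupling, and deprotect under mild conditions.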